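I must decide whether this flask can be stopped at 25 h and its target read as final, so I start from what the flask can hold at its end.

    substrate ⇌ dormant form (K1 = 2.7, k1 = 0.014 min⁻¹)
    substrate ⇌ isomer of the product (K2 = 1.9, k2 = 0.014 min⁻¹)
    crystals ⇌ target, rate k3*(cs3 - [target]) while solid is left; crystals form when [target] > cs3 (cs3 = 3.6 mM, k3 = 0.28 min⁻¹)
    substrate ⇌ target (K4 = 0.94, k4 = 0.32 min⁻¹)

substrate 0.20 M; time 25 h

- why nothing more happens at 25 h, or that something still does (it is still moving / forward and back rates have come level)
- amount of target at 25 h, in percent of the substrate charged
- amount of target if the flask were left three thousand times as long, in percent of the substrate charged

- what is said of target includes crystals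
- crystals is a solid; its amount is given per volume of the solution
- the reaction counts as stopped when no species that holds the substrate changes by six tenths of a point or more over the second half of the time
- run time (flask): 25 h

Setting a step's forward rate equal to its back rate makes time drop out and leaves a ratio of amounts. While crystals stand, dissolved target sits at its solubility, 1.80% of the charge, so level steps put substrate at 1.91%, with dormant form 2.7 times that and isomer 1.9 times that. Together these three make 10.7% of the charge. I call this the keep, the share of the charge held outside target while crystals stand and each step is level. My reckoning therefore gives target 89.3%, which is thermodynamic control. The back rate of the dormant form, taken alone, has a half-life of 2.23 h, shorter than 25 h, so I expect level rates by then.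

The forecast says forward and back rates have come level, with 89.3% at 25 h and 89.3% after the long wait, and holds that “a longer wait changes nothing”.

The simulation gives forward and back rates have come level, with 89.3% and 89.3%. The largest change over the second half is 0.17 percentage points, and the share outside target, 10.7%, equals the keep.

In this flask the forward rate of the path from substrate to target starts at 23 times that of the path to dormant form, and by 2.50 h target is 85.8%, with crystals 83.9% counted in it, dormant form 6.80% and isomer 5.40%. By 25.0 h dormant form has fallen to 5.17% and isomer to 3.64%, while crystals have risen to 87.5%. With this flask's charge moved to 0.136 M or 0.375 M, the time held, target at 25 h stands 5 points from the forecast's number.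

In a neighbour flask charged with 0.12 M, the same amount spread over the smaller charge makes the keep 17.9%, so I expect target 82.1%. The simulation gives 82.1% for that neighbour.

The constants used here are made up; the flask was simulated.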